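The indenone is cut at C-3a–C-7a, C-4–C-5 and C-6–C-7. Its benzene ring has hydrogen only at C-5 and C-6. It carries the C-7 methyl and C-4 formyl groups para to each other and shares the C-3a–C-7a edge with the five-membered ring. This is the footprint of a 1,6-diyne joined to acetylene, so one rhodium-catalysed [2+2+2] cycloaddition closes both rings. The precursor is a nona-2,7-diyn-4-one with the guaiazulen-3-yl group at C-5, a trimethylsilyl-capped tertiary carbinol at C-6 and a diethyl acetal at C-9. The cap shuts off retro-aldol cleavage and oxa-Michael closure. Base, then acid, deliver the C-2=C-3 alkene and the aldehyde.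

Key step: step 6

Remark on the chemistry: guaiazulen-3-yl stands for 3,8-dimethyl-5-(propan-2-yl)azulen-1-yl; all sp3 stereocentres made on the way (in 10, 11, 13–16 and 18) arise as racemic diastereomer mixtures, are written without stereodescriptors and are destroyed in steps 5 and 7, the target having no stereocentre.

Step 1
Reactants: 1 guaiazulene (1,4-dimethyl-7-isopropylazulene); 2 ethyl diazoacetate
Product: 3 ethyl 2-(guaiazulen-3-yl)acetate
Conditions: Cu(acac)2 (5 mol %), 2 added slowly by syringe pump, ClCH2CH2Cl, 70 °C
Reagents that add atoms: none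
Why: Metal-carbene C–H functionalisation (formal C–H insertion), in which the electrophilic copper carbene is attacked by C-3, the only free position of the nucleophilic C-1/C-3 pair of the five-membered ring, and the tropylium-type zwitterion rearomatises by proton shift, as known for azulenes and indoles with diazoacetates.

Step 2
Reactants: 4 3,3-diethoxyprop-1-yne; 5 N-methoxy-N-methylacetamide
Product: 8 5,5-diethoxypent-3-yn-2-one, via lithium acetylide 6 (not isolated), via tetrahedral adduct 7 (not isolated)
Conditions: n-BuLi, THF, −78 °C; then 5, −78 → 0 °C; aq NH4Cl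
Reagents that add atoms: none
Why: Weinreb ketone synthesis, in which acetylide 6 adds to 5 and stops at the lithium-chelated adduct 7 until the quench, so that no second addition occurs and the base-stable acetal is untouched.

Step 3
Reactants: 3 ethyl 2-(guaiazulen-3-yl)acetate; 8 5,5-diethoxypent-3-yn-2-one
Product: 11 ethyl 6,6-diethoxy-2-(guaiazulen-3-yl)-3-methyl-3-(trimethylsilyloxy)hex-4-ynoate (racemic diastereomer mixture), via lithium enolate 9 (not isolated), via lithium aldolate 10 (not isolated)
Conditions: LiN(SiMe3)2, THF, −78 °C; then 8, −78 °C; then Me3SiCl, −78 → −20 °C; aq NaHCO3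
Reagents that add atoms: chlorotrimethylsilane, C[Si](C)(C)Cl
Why: Aldol addition of a lithium ester enolate to a ketone with in situ O-silylation, in which the ester CH2 is acidic enough for LiN(SiMe3)2 (a base that leaves the weakly acidic C-4 methyl group of the azulene alone), the hard enolate adds 1,2 to the ynone carbonyl under kinetic control, Me3SiCl caps aldolate 10 before it can revert, no Lewis acid ever meets the acetal, and the two new stereocentres are formed without control because step 7 erases both.

Step 4
Reactants: 11 ethyl 6,6-diethoxy-2-(guaiazulen-3-yl)-3-methyl-3-(trimethylsilyloxy)hex-4-ynoate; 12 prop-1-ynylmagnesium bromide (commercial THF solution)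
Product: 15 9,9-diethoxy-5-(guaiazulen-3-yl)-6-methyl-6-(trimethylsilyloxy)nona-2,7-diyn-4-ol (racemic diastereomer mixture), via aluminium hemiacetal 13 (not isolated), via aldehyde 14 (not isolated)
Conditions: iBu2AlH (1.1 equiv), CH2Cl2, −78 °C; then 12 (3 equiv), −78 → 0 °C; aq KNaC4H4O6 (tartrate)
Reagents that add atoms: none
Why: One-pot partial ester reduction followed by Grignard addition, in which the hindered hemiacetal 13 holds at −78 °C and releases aldehyde 14 only on warming in the presence of excess 12, so that the elimination-prone α-aryl aldehyde is never handled, and the new carbinol centre needs no control because step 5 removes it.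

Step 5
Reactants: 15 9,9-diethoxy-5-(guaiazulen-3-yl)-6-methyl-6-(trimethylsilyloxy)nona-2,7-diyn-4-ol
Product: 16 9,9-diethoxy-5-(guaiazulen-3-yl)-6-methyl-6-(trimethylsilyloxy)nona-2,7-diyn-4-one (racemic diastereomer mixture)
Conditions: activated MnO2 (excess), CH2Cl2, rt
Reagents that add atoms: none
Why: MnO2 oxidation of a propargylic alcohol to the ynone on a neutral solid oxidant that offers neither acid to the acetal and silyl ether nor base to the now acidic C-5–H, spares the azulene and removes the uncontrolled C-4 stereocentre.

Step 6
Reactants: 16 9,9-diethoxy-5-(guaiazulen-3-yl)-6-methyl-6-(trimethylsilyloxy)nona-2,7-diyn-4-one; 17 acetylene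
Product: 18 4-(diethoxymethyl)-2-(guaiazulen-3-yl)-3,7-dimethyl-3-(trimethylsilyloxy)indan-1-one (racemic diastereomer mixture)
Conditions: RhCl(PPh3)3 (10 mol %), 17 (1 atm, solution kept saturated), toluene, 60 °C, 16 added slowly
Reagents that add atoms: none
Why: RhCl(PPh3)3 sheds PPh3, binds both alkynes of 16 and couples them oxidatively to a bicyclic rhodacyclopentadiene of trivalent rhodium, which makes the C-3a–C-7a bond and so closes the five-membered carbocycle across the three-atom tether C-1–C-2–C-3; acetylene then coordinates and inserts, and reductive elimination makes C-4–C-5 and C-6–C-7, closes the benzene ring and returns monovalent rhodium. The closest known reaction type is the rhodium-catalysed [2+2+2] cyclotrimerisation of 1,6-diynes, ynone-containing ones included, with monoalkynes or acetylene to give indanes and indanones. No stereocentre is formed and those at C-2 and C-3 are spectators, so all diastereomers of 16 converge on 18 as a mixture that step 7 levels. Regiochemistry is not at stake, because acetylene is symmetrical and the tether forces the outer alkyne carbons with their CH3 and CH(OEt)2 groups into the para-related positions C-7 and C-4. What the step needs is chemoselective capture of the rhodacycle by acetylene instead of a second diyne: both alkyne termini of 16 are substituted and insert poorly, the fully substituted tether speeds up the intramolecular coupling (Thorpe–Ingold effect), and acetylene saturation with slow addition of 16 supports this. The acetal keeps a formyl group away from a catalyst that decarbonylates aldehydes, and the silyl cap removes the free hydroxyl that would add to the ynone (6-endo oxa-Michael) or leave by retro-aldol cleavage.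

Step 7
Reactants: 18 4-(diethoxymethyl)-2-(guaiazulen-3-yl)-3,7-dimethyl-3-(trimethylsilyloxy)indan-1-one
Product: 20 2-(guaiazulen-3-yl)-3,7-dimethyl-1-oxo-1H-indene-4-carbaldehyde (target CNP0233877.0), via indenone acetal 19 (not isolated)
Conditions: DBU (1.5 equiv), THF, rt; then 1 M aq HCl, rt (one pot)
Reagents that add atoms: water, O
Why: E1cB elimination followed by acid-catalysed acetal hydrolysis, in which DBU removes the C-2–H acidified by the ketone, the enolate expels trimethylsilanolate from C-3 to give the conjugated indenone while the aldehyde is still masked (so that the vinylogously acidic C-3 methyl group finds no partner), dilute acid then frees the C-4 formyl group, and both stereocentres vanish.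

Compound list
1 | guaiazulene (1,4-dimethyl-7-isopropylazulene) | c1cc(C)c2cc(C(C)C)ccc(C)c1-2 | starting material
2 | ethyl diazoacetate | CCOC(=O)C=[N+]=[N-] | starting material
3 | ethyl 2-(guaiazulen-3-yl)acetate | CCOC(=O)Cc1cc(C)c2cc(C(C)C)ccc(C)c1-2 | intermediate
4 | 3,3-diethoxyprop-1-yne | C#CC(OCC)OCC | starting material
5 | N-methoxy-N-methylacetamide | CC(=O)N(C)OC | starting material
6 | (3,3-diethoxyprop-1-yn-1-yl)lithium | [Li]C#CC(OCC)OCC | intermediate
7 | lithium 5,5-diethoxy-2-[methoxy(methyl)amino]pent-3-yn-2-olate (tetrahedral adduct) | CC(O[Li])(N(C)OC)C#CC(OCC)OCC | intermediate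
8 | 5,5-diethoxypent-3-yn-2-one | CC(=O)C#CC(OCC)OCC | intermediate
9 | lithium enolate of 3 | CCOC(O[Li])=Cc1cc(C)c2cc(C(C)C)ccc(C)c1-2 | intermediate
10 | lithium aldolate, ethyl 6,6-diethoxy-2-(guaiazulen-3-yl)-3-lithiooxy-3-methylhex-4-ynoate (racemic diastereomer mixture) | CCOC(=O)C(c1cc(C)c2cc(C(C)C)ccc(C)c1-2)C(C)(O[Li])C#CC(OCC)OCC | intermediate
11 | ethyl 6,6-diethoxy-2-(guaiazulen-3-yl)-3-methyl-3-(trimethylsilyloxy)hex-4-ynoate (racemic diastereomer mixture) | CCOC(=O)C(c1cc(C)c2cc(C(C)C)ccc(C)c1-2)C(C)(O[Si](C)(C)C)C#CC(OCC)OCC | intermediate
12 | prop-1-ynylmagnesium bromide | CC#C[Mg]Br | starting material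
13 | diisobutylaluminium hemiacetal of 14 (O-ethyl, O-aluminium; diastereomer mixture) | CCOC(O[Al](CC(C)C)CC(C)C)C(c1cc(C)c2cc(C(C)C)ccc(C)c1-2)C(C)(O[Si](C)(C)C)C#CC(OCC)OCC | intermediate
14 | 6,6-diethoxy-2-(guaiazulen-3-yl)-3-methyl-3-(trimethylsilyloxy)hex-4-ynal (racemic diastereomer mixture) | O=CC(c1cc(C)c2cc(C(C)C)ccc(C)c1-2)C(C)(O[Si](C)(C)C)C#CC(OCC)OCC | intermediate
15 | 9,9-diethoxy-5-(guaiazulen-3-yl)-6-methyl-6-(trimethylsilyloxy)nona-2,7-diyn-4-ol (racemic diastereomer mixture) | CC#CC(O)C(c1cc(C)c2cc(C(C)C)ccc(C)c1-2)C(C)(O[Si](C)(C)C)C#CC(OCC)OCC | intermediate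
16 | 9,9-diethoxy-5-(guaiazulen-3-yl)-6-methyl-6-(trimethylsilyloxy)nona-2,7-diyn-4-one (racemic diastereomer mixture) | CC#CC(=O)C(c1cc(C)c2cc(C(C)C)ccc(C)c1-2)C(C)(O[Si](C)(C)C)C#CC(OCC)OCC | intermediate
17 | acetylene | C#C | starting material
18 | 4-(diethoxymethyl)-2-(guaiazulen-3-yl)-3,7-dimethyl-3-(trimethylsilyloxy)indan-1-one (racemic diastereomer mixture) | O=C1C(c2cc(C)c3cc(C(C)C)ccc(C)c2-3)C(C)(O[Si](C)(C)C)c2c(C(OCC)OCC)ccc(C)c21 | intermediate
19 | 4-(diethoxymethyl)-2-(guaiazulen-3-yl)-3,7-dimethylinden-1-one | CC1=C(c2cc(C)c3cc(C(C)C)ccc(C)c2-3)C(=O)c2c(C)ccc(C(OCC)OCC)c21 | intermediate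
20 | 2-(guaiazulen-3-yl)-3,7-dimethyl-1-oxo-1H-indene-4-carbaldehyde | CC1=C(c2cc(C)c3cc(C(C)C)ccc(C)c2-3)C(=O)c2c(C)ccc(C=O)c21 | target

Total step count: 7. Longest linear sequence: 6 steps (1, 3, 4, 5, 6, 7, from guaiazulene).

Steps most likely to fail

Step 6. Oxidative coupling of two hindered internal alkynes may be slow. Loss of silanol from the β-silyloxy ynone on heating, attack of liberated PPh3 on the ynone, self-coupling of the diyne or binding of rhodium to the azulene could then take over. The fallback runs the same ring construction one oxidation level lower and sets out from 15. The diynol has neither an acidic C-5–H nor a Michael acceptor, so it tolerates ethanol as co-solvent and longer heating. It is cyclotrimerised with 17 (RhCl(PPh3)3, EtOH–toluene, 60–80 °C) to 4-(diethoxymethyl)-2-(guaiazulen-3-yl)-3,7-dimethyl-3-(trimethylsilyloxy)indan-1-ol F1. Oxidation of the benzylic carbinol with MnO2 in CH2Cl2 then comes back to the route at 18. The oxidation of step 5 is only postponed, so the step count stays the same.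

Step 3. Proton transfer from the methyl ketone 8 to the basic enolate, reversal of the aldolate before silylation is complete, or conjugate addition to the ynone could erode the addition. The fallback replaces the stoichiometric enolate by a Lewis-base-catalysed Mukaiyama aldol addition and sets out from 3. Enolate 9 is silylated on oxygen (LiN(SiMe3)2, then Me3SiCl, no ketone present) and isolated as 1-ethoxy-2-(guaiazulen-3-yl)-1-(trimethylsilyloxy)ethene F2. It is then combined with 8 and catalytic NaOPh with a phosphine oxide ligand in THF at −78 °C. Only a catalytic amount of basic species is present. The turnover step transfers the silyl group to the aldolate oxygen, which makes the addition irreversible and comes back to the route directly at 11.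

Step 4. Three processes could lower the return: over-reduction before 12 meets the aldehyde, untimely collapse of the aluminium hemiacetal, and migration of the silyl group to the new magnesium alkoxide during warming. The fallback is a stepwise redox sequence that sets out from 11. Excess iBu2AlH (CH2Cl2, −78 → 0 °C) reduces the ester fully to 6,6-diethoxy-2-(guaiazulen-3-yl)-3-methyl-3-(trimethylsilyloxy)hex-4-yn-1-ol F3. Dess–Martin periodinane buffered with NaHCO3 then gives aldehyde 14, this time isolated. Reagent 12 is added at −78 °C and the alkoxide is protonated cold with acetic acid, which leaves no time for silyl transfer and comes back to the route at 15.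

Further compounds
F1 | step 6 | 4-(diethoxymethyl)-2-(guaiazulen-3-yl)-3,7-dimethyl-3-(trimethylsilyloxy)indan-1-ol (racemic diastereomer mixture) | OC1C(c2cc(C)c3cc(C(C)C)ccc(C)c2-3)C(C)(O[Si](C)(C)C)c2c(C(OCC)OCC)ccc(C)c21
F2 | step 3 | 1-ethoxy-2-(guaiazulen-3-yl)-1-(trimethylsilyloxy)ethene | CCOC(O[Si](C)(C)C)=Cc1cc(C)c2cc(C(C)C)ccc(C)c1-2
F3 | step 4 | 6,6-diethoxy-2-(guaiazulen-3-yl)-3-methyl-3-(trimethylsilyloxy)hex-4-yn-1-ol (racemic diastereomer mixture) | OCC(c1cc(C)c2cc(C(C)C)ccc(C)c1-2)C(C)(O[Si](C)(C)C)C#CC(OCC)OCC
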